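Ring B is not coupled to ring A as a finished arene but grown onto the ether oxygen. In ring B the C1' carboxyl lies beside the C6' hydroxyl and the C4' methyl beside C5'–H, so C1', C6' and the carboxyl are read as one malonate, and C4', C5' and the methyl as an isopropylidene group. The precursor is therefore a ring A aryl ether at C2' of a (3-methylbut-2-enylidene)malonate, with allyl on both malonate esters and on the ring A phenol. One base-induced operation joins C5' to an ester carbonyl (the C5'–C6' bond), closes ring B, expels allyl alcohol and aromatises to the salicylate.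

Key step: step 11

Remark: ring A is built from 2-chlororesorcinol and not by chlorinating a 3,5-dihydroxybenzoate, because electrophilic chlorination of the latter should go mainly ortho to the ester and not between the two oxygens; this costs two steps but fixes the chlorine position from the outset.

Step 1
Reactants: 1 2-chlororesorcinol (2-chlorobenzene-1,3-diol)
Product: 3 3-chloro-2,4-dihydroxybenzaldehyde, via iminium chloride 2 (not isolated)
Conditions: POCl3, DMF, MeCN, −15 °C to rt; then H2O, 50 °C
Reagents that add atoms: N,N-dimethylformamide CN(C)C=O; water O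
Why: Vilsmeier–Haack formylation of an electron-rich arene should succeed because the chloroiminium ion attacks para to one hydroxyl and ortho to the other, the two such positions of the symmetrical diol are identical and the position meta to both oxygens is inert, so only one aldehyde can form after hydrolysis of the iminium salt.

Step 2
Reactants: 3 3-chloro-2,4-dihydroxybenzaldehyde
Product: 4 4-(allyloxy)-3-chloro-2-hydroxybenzaldehyde
Conditions: allyl bromide (1.05 equiv), KHCO3, DMF, 40 °C
Reagents that add atoms: allyl bromide C=CCBr
Why: Williamson ether synthesis that should be selective because hydrogencarbonate ionises the free para hydroxyl, made more acidic by the aldehyde and the neighbouring chlorine, while the ortho hydroxyl stays tied up in its hydrogen bond to the carbonyl, as in the established 4-O-alkylation of 2,4-dihydroxybenzaldehydes.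

Step 3
Reactants: 4 4-(allyloxy)-3-chloro-2-hydroxybenzaldehyde
Product: 5 4-(allyloxy)-3-chloro-2-methoxybenzaldehyde
Conditions: MeI, K2CO3, DMF, 40 °C
Reagents that add atoms: iodomethane CI
Why: Williamson methylation of the remaining chelated phenol, which the stronger base carbonate in a dipolar solvent ionises fully, and nothing else in the molecule can be alkylated.

Step 4
Reactants: 5 4-(allyloxy)-3-chloro-2-methoxybenzaldehyde
Product: 7 4-(allyloxy)-3-chloro-2-methoxyphenol, via aryl formate 6 (not isolated)
Conditions: 30% H2O2, cat. H2SO4, MeOH, rt
Reagents that add atoms: hydrogen peroxide OO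
Why: Acid-catalysed Dakin oxidation (a Baeyer–Villiger-type aryl shift in the peroxide adduct of the aldehyde) should work because the ring carries a para and an ortho alkoxy group that favour aryl over hydride migration, the formate is cleaved by methanol in the same flask, and hydrogen peroxide without a peracid or metal does not epoxidise the allyl group.

Step 5
Reactants: 7 4-(allyloxy)-3-chloro-2-methoxyphenol
Product: 8 5-(allyloxy)-4-chloro-2-hydroxy-3-methoxybenzaldehyde
Conditions: MgCl2, Et3N, (CH2O)n, MeCN, reflux
Reagents that add atoms: formaldehyde (as paraformaldehyde) C=O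
Why: Magnesium-mediated ortho-formylation of a phenol, in which formaldehyde is delivered inside the aryloxymagnesium chloride complex and a second formaldehyde takes up hydride, is specific for the position next to the hydroxyl, and only one such position (C6 of the phenol) is unsubstituted.

Step 6
Reactants: 8 5-(allyloxy)-4-chloro-2-hydroxy-3-methoxybenzaldehyde
Product: 9 5-(allyloxy)-4-chloro-2-hydroxy-3-methoxybenzoic acid
Conditions: NaClO2, NaH2PO4, 2-methyl-2-butene (excess), t-BuOH–H2O, 0 °C to rt
Reagents that add atoms: NaClO2 (sodium chlorite) [Na+].[O-]Cl=O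
Why: Pinnick oxidation converts the aldehyde into the acid with chlorous acid at about pH 4 without touching the phenol, the allyl ether or the aryl chloride, the alkene scavenger removing hypochlorous acid before it can chlorinate the one free ring position.

Step 7
Reactants: 9 5-(allyloxy)-4-chloro-2-hydroxy-3-methoxybenzoic acid
Product: 10 methyl 5-(allyloxy)-4-chloro-2-hydroxy-3-methoxybenzoate
Conditions: MeI, KHCO3, DMF, rt
Reagents that add atoms: iodomethane CI
Why: SN2 esterification of the carboxylate, selective because hydrogencarbonate deprotonates the acid but not the phenol held in a hydrogen bond to the carboxyl group.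

Step 8
Reactants: 11 diallyl malonate; 12 3-methylbut-2-enoyl chloride
Product: 13 diallyl 2-(3-methylbut-2-enoyl)malonate
Conditions: MgCl2, Et3N, MeCN, 0 °C; then 12, 0 °C to rt; aq. HCl work-up
Reagents that add atoms: none
Why: Magnesium-enolate C-acylation of a malonate (a crossed Claisen-type acylation) in which chelation to magnesium allows triethylamine to deprotonate the malonate, directs the acid chloride to carbon and holds the more acidic tricarbonyl product as its enolate, which prevents a second acylation.

Step 9
Reactants: 13 diallyl 2-(3-methylbut-2-enoyl)malonate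
Product: 14 diallyl 2-(1-chloro-3-methylbut-2-en-1-ylidene)malonate
Conditions: POCl3, n-Bu3N, toluene, 80 °C
Reagents that add atoms: phosphoryl chloride O=P(Cl)(Cl)Cl
Why: Deoxychlorination of the enol of a 2-acylmalonate through its dichlorophosphate, a vinylogous version of acid chloride formation and the usual way to (1-chloroalkylidene)malonates, with no alkene geometry to control because the two ester groups are the same.

Step 10
Reactants: 10 methyl 5-(allyloxy)-4-chloro-2-hydroxy-3-methoxybenzoate; 14 diallyl 2-(1-chloro-3-methylbut-2-en-1-ylidene)malonate
Product: 15 diallyl 2-{1-[4-(allyloxy)-3-chloro-2-methoxy-6-(methoxycarbonyl)phenoxy]-3-methylbut-2-en-1-ylidene}malonate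
Conditions: NaH (1.0 equiv), THF, 0 °C; then 14, 0 °C to rt
Reagents that add atoms: none
Why: Nucleophilic vinylic substitution by addition–elimination: the phenoxide adds to the chlorine-bearing carbon, which is doubly activated by the two esters, the malonate-stabilised adduct expels chloride, and one equivalent of base leaves nothing to deprotonate the methyl groups of the product.

Step 11
Reactants: 15 diallyl 2-{1-[4-(allyloxy)-3-chloro-2-methoxy-6-(methoxycarbonyl)phenoxy]-3-methylbut-2-en-1-ylidene}malonate
Product: 17 allyl 2-[4-(allyloxy)-3-chloro-2-methoxy-6-(methoxycarbonyl)phenoxy]-6-hydroxy-4-methylbenzoate, via cyclohexadienone 16 (not isolated)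
Conditions: LiN(SiMe3)2 (2.5 equiv), THF, −78 to −20 °C; AcOH, −78 °C
Reagents that add atoms: none
Why: LiN(SiMe3)2 removes a proton from a methyl of the isopropylidene unit to give a trienolate delocalised from C5' through C3' onto both malonate esters, its CH2 terminus (C5') adds to the carbonyl carbon (C6') of the ester lying cis to the diene, the tetrahedral intermediate expels lithium allyl oxide, and dienone 16 is deprotonated at once to the aromatic phenoxide, which makes the sequence irreversible. The closest known reaction type is the Dieckmann-type (intramolecular Claisen) benzannulation in which an extended enolate of an unsaturated 1,3-dicarbonyl or alkylidene malonate chain closes onto an ester to give a salicylate. Ring B closes in a 6-exo-trig mode (equivalently a 6π closure of the hexatrienolate), and no stereocentre is formed. The step needs closure of C5' onto a malonate ester in preference to closure of the malonate carbon C1' onto the ring A ester or to loss of aryloxide: the C1' closure would give a quaternary, non-enolisable β-keto diester that no deprotonation can drain from the equilibrium, and C5' could reach the ring A ester only through an eight-membered ring. The two methyls on C4' and the two identical esters on C1' guarantee a cis methyl and a cis ester, so no alkene geometry has to be set. Excess amide base keeps all substrate as the non-electrophilic trienolate, and the cold acetic acid quench destroys the allyl oxide before it can exchange with the methyl ester or displace the aryloxide.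

Step 12
Reactants: 17 allyl 2-[4-(allyloxy)-3-chloro-2-methoxy-6-(methoxycarbonyl)phenoxy]-6-hydroxy-4-methylbenzoate
Product: 18 2-[3-chloro-4-hydroxy-2-methoxy-6-(methoxycarbonyl)phenoxy]-6-hydroxy-4-methylbenzoic acid (target)
Conditions: Pd(PPh3)4 (5 mol %), morpholine (10 equiv), THF, rt; then dilute aq. HCl
Reagents that add atoms: none
Why: Tsuji–Trost deallylation in which zerovalent palladium ionises both the allyl ester and the allyl aryl ether to π-allyl complexes that morpholine captures, at room temperature and without acid or strong base, so the methyl ester, the aryl chloride and the 2,6-dioxygenated benzoic acid survive.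

Compound list (no compound in the route has a stereocentre)

1 | 2-chlororesorcinol (2-chlorobenzene-1,3-diol) | Oc1cccc(O)c1Cl | starting material
2 | N-[(3-chloro-2,4-dihydroxyphenyl)methylidene]-N-methylmethanaminium chloride | C[N+](C)=Cc1ccc(O)c(Cl)c1O.[Cl-] | intermediate (not isolated)
3 | 3-chloro-2,4-dihydroxybenzaldehyde | O=Cc1ccc(O)c(Cl)c1O | intermediate
4 | 4-(allyloxy)-3-chloro-2-hydroxybenzaldehyde | O=Cc1ccc(OCC=C)c(Cl)c1O | intermediate
5 | 4-(allyloxy)-3-chloro-2-methoxybenzaldehyde | COc1c(C=O)ccc(OCC=C)c1Cl | intermediate
6 | 4-(allyloxy)-3-chloro-2-methoxyphenyl formate | COc1c(OC=O)ccc(OCC=C)c1Cl | intermediate (not isolated)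
7 | 4-(allyloxy)-3-chloro-2-methoxyphenol | COc1c(O)ccc(OCC=C)c1Cl | intermediate
8 | 5-(allyloxy)-4-chloro-2-hydroxy-3-methoxybenzaldehyde | COc1c(O)c(C=O)cc(OCC=C)c1Cl | intermediate
9 | 5-(allyloxy)-4-chloro-2-hydroxy-3-methoxybenzoic acid | COc1c(O)c(C(=O)O)cc(OCC=C)c1Cl | intermediate
10 | methyl 5-(allyloxy)-4-chloro-2-hydroxy-3-methoxybenzoate | COC(=O)c1cc(OCC=C)c(Cl)c(OC)c1O | intermediate
11 | diallyl malonate | C=CCOC(=O)CC(=O)OCC=C | starting material
12 | 3-methylbut-2-enoyl chloride | CC(C)=CC(Cl)=O | starting material
13 | diallyl 2-(3-methylbut-2-enoyl)malonate | CC(C)=CC(=O)C(C(=O)OCC=C)C(=O)OCC=C | intermediate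
14 | diallyl 2-(1-chloro-3-methylbut-2-en-1-ylidene)malonate | CC(C)=CC(Cl)=C(C(=O)OCC=C)C(=O)OCC=C | intermediate
15 | diallyl 2-{1-[4-(allyloxy)-3-chloro-2-methoxy-6-(methoxycarbonyl)phenoxy]-3-methylbut-2-en-1-ylidene}malonate | COC(=O)c1cc(OCC=C)c(Cl)c(OC)c1OC(C=C(C)C)=C(C(=O)OCC=C)C(=O)OCC=C | intermediate
16 | allyl 2-[4-(allyloxy)-3-chloro-2-methoxy-6-(methoxycarbonyl)phenoxy]-4-methyl-6-oxocyclohexa-1,3-diene-1-carboxylate | C=CCOC(=O)C1=C(Oc2c(OC)c(Cl)c(OCC=C)cc2C(=O)OC)C=C(C)CC1=O | intermediate (not isolated)
17 | allyl 2-[4-(allyloxy)-3-chloro-2-methoxy-6-(methoxycarbonyl)phenoxy]-6-hydroxy-4-methylbenzoate | COC(=O)c1cc(OCC=C)c(Cl)c(OC)c1Oc1cc(C)cc(O)c1C(=O)OCC=C | intermediate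
18 | 2-[3-chloro-4-hydroxy-2-methoxy-6-(methoxycarbonyl)phenoxy]-6-hydroxy-4-methylbenzoic acid | COC(=O)c1cc(O)c(Cl)c(OC)c1Oc1cc(C)cc(O)c1C(=O)O | target

Total step count: 12. Longest linear sequence: 10 steps (steps 1–7, 10, 11, 12).

Steps most likely to fail

1. Step 11. The trienolate may close only on warming, and by then the allyl oxide that the closure sets free can exchange with the ring A methyl ester or displace the aryloxide from substrate not yet cyclised. The fallback sets out from 10 and returns at 18, making the diaryl ether by aromatic substitution instead of annulation. 3,5-Difluorotoluene is lithiated between the fluorines (LiN(i-Pr)2, THF, −78 °C) and formylated with DMF to 2,6-difluoro-4-methylbenzaldehyde F1. One equivalent of sodium allyl oxide (allyl alcohol, NaH, THF, 0 °C) replaces one fluoride to give 2-(allyloxy)-6-fluoro-4-methylbenzaldehyde F2. The phenoxide of 10 (Cs2CO3, DMSO, 100 °C) then displaces the second, aldehyde-activated fluoride to give methyl 5-(allyloxy)-2-[3-(allyloxy)-2-formyl-5-methylphenoxy]-4-chloro-3-methoxybenzoate F3. Pinnick oxidation (NaClO2, NaH2PO4, 2-methyl-2-butene) gives 2-(allyloxy)-6-[4-(allyloxy)-3-chloro-2-methoxy-6-(methoxycarbonyl)phenoxy]-4-methylbenzoic acid F4, and Pd(PPh3)4 with morpholine removes both allyl ethers to give 18.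

2. Step 10. Addition of the chelated, doubly ortho-substituted phenoxide to a fully substituted alkene carbon may be slower than base-induced loss of HCl from 14 and oligomerisation of what results. The fallback sets out from 14 and 10 and returns at 15, turning the elimination into the productive path. Chloride 14 is added slowly to 10 and Et3N in MeCN at 0 °C, so that dehydrochlorination gives the vinylallene diallyl 2-(3-methylbuta-1,3-dien-1-ylidene)malonate F5 in low concentration. Its unhindered sp carbon should take up the phenol in a base-catalysed oxa-Michael addition, and a proton shift under the same base gives 15.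

3. Step 9. Hot POCl3 and the ammonium chloride formed may add HCl across the isopropylidene double bond, let an ester oxygen cyclise onto it, or dehydrochlorinate the product. The fallback sets out from 13 and returns at 15, activating the enol cold as a sulfonate. Tf2O and i-Pr2NEt in CH2Cl2 at −78 °C should give diallyl 2-{3-methyl-1-[(trifluoromethylsulfonyl)oxy]but-2-en-1-ylidene}malonate F6. The sodium phenoxide of 10 (THF, 0 °C) then displaces triflate by addition–elimination to give 15 without passing through 14.

Further compounds

F1 | step 11 | 2,6-difluoro-4-methylbenzaldehyde | Cc1cc(F)c(C=O)c(F)c1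
F2 | step 11 | 2-(allyloxy)-6-fluoro-4-methylbenzaldehyde | Cc1cc(F)c(C=O)c(OCC=C)c1
F3 | step 11 | methyl 5-(allyloxy)-2-[3-(allyloxy)-2-formyl-5-methylphenoxy]-4-chloro-3-methoxybenzoate | COC(=O)c1cc(OCC=C)c(Cl)c(OC)c1Oc1cc(C)cc(OCC=C)c1C=O
F4 | step 11 | 2-(allyloxy)-6-[4-(allyloxy)-3-chloro-2-methoxy-6-(methoxycarbonyl)phenoxy]-4-methylbenzoic acid | COC(=O)c1cc(OCC=C)c(Cl)c(OC)c1Oc1cc(C)cc(OCC=C)c1C(=O)O
F5 | step 10 | diallyl 2-(3-methylbuta-1,3-dien-1-ylidene)malonate | C=C(C)C=C=C(C(=O)OCC=C)C(=O)OCC=C
F6 | step 9 | diallyl 2-{3-methyl-1-[(trifluoromethylsulfonyl)oxy]but-2-en-1-ylidene}malonate | CC(C)=CC(OS(=O)(=O)C(F)(F)F)=C(C(=O)OCC=C)C(=O)OCC=C
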